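## The problem

The target joins two polyketide-type halves, a 6-ethyl-4-hydroxy-5-methylpyran-2-one and an 8-acyl-3,5,7-trihydroxy-2,2-dimethylchroman, through one methylene carbon between pyranone C3 and chroman C6 (chroman numbering O1, C2, C3, C4, C4a, C5–C8, C8a is used for the bicyclic half). Each half has exactly one nucleophilic C–H carbon, so the bridge has to be made as a crossed coupling with a one-carbon electrophile that avoids the two symmetrical dimers. The benzene ring is fully substituted and carries three oxygens that must be told apart: the pyran oxygen has to sit on C8a, between the acyl carbon C8 and C4a, while the oxygen on C5, which flanks C4a on the other side, must end as a free hydroxyl. There are two stereocentres, C3 of the chroman (S) and C2 of the 2-methylbutanoyl chain (S). They lie six bonds apart and cannot steer one another, so the chain centre has to be bought and kept away from enolisation, C3 has to be set by a reagent, and an error at C3 gives a diastereomer that will be hard to remove. Several groups are fragile: the α-branched aryl ketone (epimerisation), the electron-rich phloroglucinol nucleus (oxidation, C- versus O-alkylation), the tertiary alkyl aryl ether (acid-induced reopening), and the lactone of the pyranone (alkoxide). Any epoxy-phenol on the way closes 5-exo under base and 6-endo under acid. The feature that opens the route is that ring carbons C8a, C4a, C5, C6, C7 and C8 plus the ketone carbon form a tetraketide chain. The acylphloroglucinol with its C4a substituent is therefore a constitutional isomer of a 3-substituted 4-hydroxy-6-(2-oxoalkyl)pyran-2-one, whose lactone carbonyl maps onto C8a, C3 onto C4a and the side-chain methylene onto C8.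

## Retrosynthesis

**Bridge.** Both C–C bonds at the bridging methylene of 19 are cut (chroman C6–CH2 and CH2–pyranone C3), which gives chroman triol 12, pyranone 16 and a one-carbon electrophile. No other cut gives two stable, separately purified halves of similar size. The forward reaction must be a crossed coupling. This is arranged by first aminomethylating 12, whose C6 is its only free ring carbon, to Mannich base 17. Loss of dimethylamine then gives ortho-quinone methide 18, which only the pyranone can trap, since 17 has no unsubstituted position left.

**Pyranone.** Pyranone 16 is cut at C4–C5 and O1–C2 into malonyl dichloride 15 and silyl enol ether 14, made from pentan-3-one 13. The ketone is symmetric, so enolisation has no regiochemical issue, and the whole ring comes from two bulk chemicals.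

**Pyran ring of the chroman.** After removing the two silyl ethers (12 from 11), the O1–C2 bond of 11 is cut to give epoxy-phenol 10, and removal of the epoxide oxygen leads to prenyl arene 9. Cutting O1–C8a instead would need an aryl–oxygen bond formation on a fully substituted ring, and cutting C4–C4a would give up the prenyl handle. The forward step has three demands:
- the olefin must be epoxidised on the face that gives the (S)-epoxide;
- the phenol must attack the tertiary carbon (6-endo, acid) and not the secondary one (5-exo, base), so that the secondary C–O bond is untouched and (S)-epoxide becomes (3S)-alcohol;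
- only the oxygen on the future C8a may take part, which is why the C5 oxygen is silylated in 9.

**Differentiation of the oxygens.** Compound 9 comes from triol 8 by silylation of two of its three hydroxyls. The hydroxyl between acyl and prenyl is the most hindered and is hydrogen-bonded to the ketone, so it is the one that should stay free. This removes only protecting groups but fixes the regiochemistry of ring closure.

**Benzene ring (key cut).** In 8 the bond between the acyl-bearing carbon and the hydroxyl-bearing carbon next to the prenyl group (future C8–C8a) is cut, via open triketo ester 7, back to pyranone 6, an isomer of 8. The neighbouring cuts are the aryl–acyl bond (Friedel–Crafts acylation) and the aryl–prenyl bond (C-prenylation of an acylphloroglucinol). Both start from phloroglucinol and both are weaker: mono-C-prenylation of a trihydroxyarene is statistical, and Lewis-acid acylation with an α-branched chiral acid chloride risks the chain stereocentre. The Claisen cut places the prenyl group before the arene exists and trades a hexasubstituted benzene for a disubstituted pyranone. The forward reaction must open the lactone and reclose by Claisen rather than aldol condensation.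

**Side chain of the pyranone.** The CH2–C(=O) bond of 6 is cut to the dianion of prenyl pyranone 3 and the N-methoxy-N-methylamide 5. This is the natural polarity of the 6-methyl group and brings the stereocentre in from a commercial acid without making it part of an enolate.

**Starting materials.** Pyranone 3 is cut at C3–CH2 into 4-hydroxy-6-methylpyran-2-one 1 and prenyl acetate 2 (palladium-catalysed allylation, which favours C over O). Amide 5 comes from (S)-2-methylbutanoic acid 4.

## Roads not taken

**Alternative 1:** The pyranone ring is made last, by cutting pyranone C4–C5 and O1–C2 in the target. In the forward sense an arylmethylmalonyl dichloride A2, carrying the finished tri-O-benzylated chroman, is condensed with silyl enol ether 14 to give the tri-O-benzyl ether A1, and hydrogenolysis then gives 19.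
- Merits: the bridge carbon is part of the malonate from the start, so no crossed three-component coupling is needed and no symmetrical dimer can form.
- Weak points for this target: the most valuable intermediate is exposed to acid chloride formation and to an annulation that liberates HCl, in the presence of the epimerisable ketone and the tertiary alkyl aryl ether. α-Substituted malonyl dichlorides tend to ketene formation and annulate less cleanly than the parent. Three benzyl ethers, one on a hindered secondary alcohol and one on a chelated phenol, have to be put on and taken off.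
- Comparison: on bridge chemoselectivity this road is better in principle. The chosen plan answers by aminomethylating the arene, which has a single reactive carbon, and by using the cheap pyranone 16 in excess; it uses the same annulation on the simple dichloride 15, and it needs no benzyl groups. Alternative 1 also leaves open how the arene is made.

**Alternative 2:** The benzene ring is cut into a 3-tert-butoxy-4-prenylcyclobutenone A4 and an isoleucine-derived siloxyalkyne A5. Heating them together should form C8a–C8 and C6–C7 in a [2+2] step and C8a–C4a by 6π-electrocyclisation, giving pentasubstituted phenol A3 (Danheiser benzannulation).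
- Merits: all three oxygens are differentiated by construction (free hydroxyl on C8a next to the prenyl group, tert-butyl ether on C5, silyl ether on C7), and the substitution pattern is unambiguous.
- Weak points: both partners need multistep syntheses. The side chain arrives as a protected carbinol that must later be deprotected and oxidised next to the stereocentre. The thermal cascade has to tolerate a prenyl group and an acid-labile tert-butyl ether.
- Comparison: in differentiating the oxygens this road is clearly better than the chosen plan, which relies on a chelation- and steric-controlled bis-silylation (step 5). Against that, the chosen plan reaches the arene in four steps from bulk chemicals and carries the ketone at its final oxidation level.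

**Alternative 3:** The C3–O bond is traced to a chromene. A 5,7-bis(benzyloxy)-8-acyl-2,2-dimethylchromene A7 is epoxidised with Jacobsen's (salen)MnCl complex and NaOCl to the (3S,4S)-epoxide A6. Hydrogenolysis of the benzylic C4–O bond, which also removes the benzyl ethers, would give 12.
- Merits: asymmetric epoxidation of 2,2-dimethylchromenes is among the most dependable reactions of its kind. The ring is already closed, so there is no 5-exo/6-endo question, and one hydrogenolysis does two jobs.
- Weak points: the chromene must still be closed onto the correct oxygen of an acylphloroglucinol. The very electron-rich epoxide A6 is prone to acid-induced opening at C4. Hydrogenolysis has to cleave the benzylic C–O bond while sparing the aryl ketone. The road is also silent on how the arene is built.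
- Comparison: the enantioselectivity expected here is probably higher than for the Shi epoxidation of a prenyl side chain (step 6), and ring-size control is intrinsic. The chosen plan is shorter by a redox step and avoids benzyl ethers, and it keeps this chemistry in reserve, with silyl in place of benzyl groups, as the fallback for step 6.

Key step: step 4

Assumption: the sense of induction in step 6 is assigned from the spiro transition-state model of the Shi epoxidation (the D-fructose-derived ketone gives (R)-epoxides from RCH2CH=CMe2), so the L-fructose-derived ketone is specified for the (S)-epoxide.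

## Route

Step 1
Reactants: 1 4-hydroxy-6-methylpyran-2-one; 2 3-methylbut-2-enyl acetate (prenyl acetate)
Product: 3 4-hydroxy-6-methyl-3-(3-methylbut-2-enyl)pyran-2-one
Conditions: Pd(PPh3)4 (5 mol%), DBU, toluene, 60 °C (1 in 1.5-fold excess)
Reagents that add atoms: none
Why: Tsuji–Trost allylation: the pyranone anion, a soft carbon nucleophile, attacks the 1,1-dimethylallyl–palladium complex at its unsubstituted terminus and so gives the linear prenyl group at C3; any 4-O-prenyl ether re-ionises under zerovalent palladium and is funnelled to the C-alkylated product, and the excess of 1 suppresses a second allylation.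

Step 2
Reactants: 4 (S)-2-methylbutanoic acid
Product: 5 (S)-N-methoxy-N,2-dimethylbutanamide
Conditions: CDI, CH2Cl2, 0 °C to rt; then MeNH(OMe)·HCl, rt
Reagents that add atoms: N,O-dimethylhydroxylamine hydrochloride, CNOC.Cl
Why: Amide formation through the acyl imidazole; no base able to enolise the acyl donor is present, so the (S)-centre is carried over unchanged.

Step 3
Reactants: 3 4-hydroxy-6-methyl-3-(3-methylbut-2-enyl)pyran-2-one; 5 (S)-N-methoxy-N,2-dimethylbutanamide
Product: 6 4-hydroxy-6-[(3S)-3-methyl-2-oxopentyl]-3-(3-methylbut-2-enyl)pyran-2-one
Conditions: LiN(iPr)2 (2.1 equiv), THF/DMPU, −78 °C; then 5 (1.1 equiv), −78 to 0 °C; cold 1 M HCl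
Reagents that add atoms: none
Why: Acylation of the pyranone dianion at its most basic site, the 6-methylene carbon; the N-methoxy-N-methylamide forms a stable lithium chelate that releases the ketone only on acidic work-up, which prevents over-addition and proton transfer from the product, and the stereocentre of 5 never becomes part of an enolate.

Step 4
Reactants: 6 4-hydroxy-6-[(3S)-3-methyl-2-oxopentyl]-3-(3-methylbut-2-enyl)pyran-2-one
Product: 8 (S)-2-methyl-1-[2,4,6-trihydroxy-3-(3-methylbut-2-enyl)phenyl]butan-1-one, via triketo ester 7 (not isolated)
Conditions: Mg(OMe)2 (6 equiv), MeOH, reflux; then 1 M HCl, 0 °C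
Reagents that add atoms: none
Why: Methoxide, delivered within a magnesium chelate of the 4-oxido-2-pyranone, adds to the lactone carbonyl and opens the ring to the magnesium enolate of triketo ester 7. The C6 methylene of 7, flanked by the C5 and C7 ketones, attacks the ester carbonyl in a 6-exo-trig Claisen condensation, which forms the bond between the acyl-bearing carbon and the future C8a and closes the only new ring; loss of methoxide and enolisation give the aromatic triol. The closest known reaction type is the magnesium methoxide-mediated conversion of 6-(2-oxoalkyl)-4-hydroxy-2-pyranones (tetraketide lactones) into acylphloroglucinols, here with the 3-prenyl group as a spectator. No stereocentre is created, and the (S)-centre should be retained because the adjacent ketone is enolised only toward the doubly activated methylene and afterwards sits in a phenoxide-conjugated, weakly acidic aryl ketone. The selectivity needed is Claisen over aldol closure: magnesium holds the polyketone folded as a chelated enolate, and the competing aldol attack of the prenylated C2 on the C7 ketone would create a quaternary carbon that cannot aromatise and therefore reverts, whereas aromatisation makes the Claisen path irreversible. Because C2 already carries the prenyl group, the arene is formed mono-C-prenylated next to the hydroxyl that derives from the ester carbonyl.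

Step 5
Reactants: 8 (S)-2-methyl-1-[2,4,6-trihydroxy-3-(3-methylbut-2-enyl)phenyl]butan-1-one
Product: 9 (S)-1-[4,6-bis(tert-butyldimethylsilyloxy)-2-hydroxy-3-(3-methylbut-2-enyl)phenyl]-2-methylbutan-1-one
Conditions: TBSCl (2.2 equiv), imidazole, DMF, 0 °C to rt
Reagents that add atoms: tert-butyldimethylsilyl chloride (TBSCl), CC(C)(C)[Si](C)(C)Cl
Why: Imidazole-promoted silyl ether formation: the para hydroxyl (most acidic) and the unhindered ortho hydroxyl should react, whereas the hydroxyl between the acyl and prenyl groups is flanked on both sides and hydrogen-bonded to the ketone, so it stays free as the future ring oxygen.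

Step 6
Reactants: 9 (S)-1-[4,6-bis(tert-butyldimethylsilyloxy)-2-hydroxy-3-(3-methylbut-2-enyl)phenyl]-2-methylbutan-1-one
Product: 11 (S)-1-[(3S)-5,7-bis(tert-butyldimethylsilyloxy)-3-hydroxy-2,2-dimethylchroman-8-yl]-2-methylbutan-1-one, via epoxide 10 (not isolated)
Conditions: L-fructose-derived Shi ketone (1.0 equiv), KHSO5 (as the triple salt 2KHSO5·KHSO4·K2SO4), NaHCO3 buffer (pH about 8), Bu4NHSO4 (cat.), MeCN/aq. Na2H2(edta), 0 °C; extract; then CSA (10 mol%), CH2Cl2, 0 °C
Reagents that add atoms: potassium peroxymonosulfate (KHSO5), [K+].[O-]S(=O)(=O)OO
Why: Shi epoxidation followed by acid-catalysed 6-endo epoxide opening: the chiral dioxirane attacks the trisubstituted olefin through a spiro transition state, the catalyst enantiomer being chosen for the (S)-epoxide; buffering near pH 8 keeps the chelated phenol protonated so that it is neither oxidised nor closes 5-exo; CSA then directs the phenol to the tertiary epoxide carbon and leaves the secondary C–O bond untouched, so the (S)-epoxide should become the (3S)-chromanol, while the silylated para oxygen cannot compete.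

Step 7
Reactants: 11 (S)-1-[(3S)-5,7-bis(tert-butyldimethylsilyloxy)-3-hydroxy-2,2-dimethylchroman-8-yl]-2-methylbutan-1-one
Product: 12 (S)-2-methyl-1-[(3S)-3,5,7-trihydroxy-2,2-dimethylchroman-8-yl]butan-1-one
Conditions: Bu4NF (2.2 equiv), AcOH (2.5 equiv), THF, 0 °C
Reagents that add atoms: none
Why: Fluoride cleavage of aryl silyl ethers; buffering with acetic acid avoids a free phloroglucinol polyanion (air oxidation, enolisation next to the ketone), and the tertiary alkyl aryl ether and the secondary alcohol are inert.

Step 8
Reactants: 13 pentan-3-one
Product: 14 (Z)-3-(trimethylsilyloxy)pent-2-ene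
Conditions: TMSOTf, Et3N, Et2O, 0 °C to rt
Reagents that add atoms: trimethylsilyl trifluoromethanesulfonate (TMSOTf), C[Si](C)(C)OS(=O)(=O)C(F)(F)F
Why: Silyl enol ether formation by soft enolisation; the ketone is symmetric, so only one regioisomer is possible, and the double-bond geometry does not matter because it is lost in step 9.

Step 9
Reactants: 14 (Z)-3-(trimethylsilyloxy)pent-2-ene; 15 malonyl dichloride
Product: 16 6-ethyl-4-hydroxy-5-methylpyran-2-one
Conditions: Et2O, −78 °C to rt
Reagents that add atoms: none
Why: Pyranone annulation of a silyl enol ether with malonyl dichloride: C-acylation at the enol carbon, then O-acylation of the resulting enol by the second acid chloride closes the lactone, and tautomerisation gives the 4-hydroxy-2-pyranone with ethyl on C6 and methyl on C5.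

Step 10
Reactants: 12 (S)-2-methyl-1-[(3S)-3,5,7-trihydroxy-2,2-dimethylchroman-8-yl]butan-1-one; 16 6-ethyl-4-hydroxy-5-methylpyran-2-one
Product: 19 6-ethyl-4-hydroxy-5-methyl-3-{[(3S)-3,5,7-trihydroxy-2,2-dimethyl-8-[(2S)-2-methylbutanoyl]chroman-6-yl]methyl}pyran-2-one, via Mannich base 17 (not isolated), via ortho-quinone methide 18 (not isolated)
Conditions: Me2N=CH2+ I− (1.0 equiv), MeCN, 0 °C to rt; then 16 (1.5 equiv), NaOAc (20 mol%), 60 °C
Reagents that add atoms: N,N-dimethylmethyleneiminium iodide (Eschenmoser's salt), C=[N+](C)C.[I-]
Why: Mannich reaction followed by elimination and conjugate addition: the iminium ion attacks C6, the only unsubstituted and doubly hydroxyl-activated carbon of 12; on warming with acetate the Mannich base loses dimethylamine to quinone methide 18, which is captured at its exocyclic carbon by the nucleophilic C3 of pyranone 16 and rearomatises; since 17 has no free ring position the arene cannot dimerise, and 16 is used in excess.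

## Compound list

1 | 4-hydroxy-6-methylpyran-2-one | Cc1cc(O)cc(=O)o1 | starting material
2 | 3-methylbut-2-enyl acetate (prenyl acetate) | CC(C)=CCOC(C)=O | starting material
3 | 4-hydroxy-6-methyl-3-(3-methylbut-2-enyl)pyran-2-one | Cc1cc(O)c(CC=C(C)C)c(=O)o1 | intermediate
4 | (S)-2-methylbutanoic acid | OC(=O)[C@@H](C)CC | starting material
5 | (S)-N-methoxy-N,2-dimethylbutanamide | CON(C)C(=O)[C@@H](C)CC | intermediate
6 | 4-hydroxy-6-[(3S)-3-methyl-2-oxopentyl]-3-(3-methylbut-2-enyl)pyran-2-one | O=C(Cc1cc(O)c(CC=C(C)C)c(=O)o1)[C@@H](C)CC | intermediate
7 | methyl (8S)-8-methyl-2-(3-methylbut-2-enyl)-3,5,7-trioxodecanoate (present as its magnesium enolate; C2 not defined) | COC(=O)C(CC=C(C)C)C(=O)CC(=O)CC(=O)[C@@H](C)CC | intermediate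
8 | (S)-2-methyl-1-[2,4,6-trihydroxy-3-(3-methylbut-2-enyl)phenyl]butan-1-one | O=C([C@@H](C)CC)c1c(O)cc(O)c(CC=C(C)C)c1O | intermediate
9 | (S)-1-[4,6-bis(tert-butyldimethylsilyloxy)-2-hydroxy-3-(3-methylbut-2-enyl)phenyl]-2-methylbutan-1-one | O=C([C@@H](C)CC)c1c(O[Si](C)(C)C(C)(C)C)cc(O[Si](C)(C)C(C)(C)C)c(CC=C(C)C)c1O | intermediate
10 | (S)-1-[4,6-bis(tert-butyldimethylsilyloxy)-3-{[(2S)-3,3-dimethyloxiran-2-yl]methyl}-2-hydroxyphenyl]-2-methylbutan-1-one | O=C([C@@H](C)CC)c1c(O[Si](C)(C)C(C)(C)C)cc(O[Si](C)(C)C(C)(C)C)c(C[C@@H]2OC2(C)C)c1O | intermediate
11 | (S)-1-[(3S)-5,7-bis(tert-butyldimethylsilyloxy)-3-hydroxy-2,2-dimethylchroman-8-yl]-2-methylbutan-1-one | O=C([C@@H](C)CC)c1c(O[Si](C)(C)C(C)(C)C)cc(O[Si](C)(C)C(C)(C)C)c2c1OC(C)(C)[C@@H](O)C2 | intermediate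
12 | (S)-2-methyl-1-[(3S)-3,5,7-trihydroxy-2,2-dimethylchroman-8-yl]butan-1-one | O=C([C@@H](C)CC)c1c(O)cc(O)c2c1OC(C)(C)[C@@H](O)C2 | intermediate
13 | pentan-3-one | CCC(=O)CC | starting material
14 | (Z)-3-(trimethylsilyloxy)pent-2-ene | C/C=C(\O[Si](C)(C)C)CC | intermediate
15 | malonyl dichloride (propanedioyl dichloride) | O=C(Cl)CC(=O)Cl | starting material
16 | 6-ethyl-4-hydroxy-5-methylpyran-2-one | CCc1oc(=O)cc(O)c1C | intermediate
17 | (S)-1-[(3S)-6-[(dimethylamino)methyl]-3,5,7-trihydroxy-2,2-dimethylchroman-8-yl]-2-methylbutan-1-one (formed as its hydroiodide) | O=C([C@@H](C)CC)c1c(O)c(CN(C)C)c(O)c2c1OC(C)(C)[C@@H](O)C2 | intermediate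
18 | (3S)-3,7-dihydroxy-2,2-dimethyl-8-[(2S)-2-methylbutanoyl]-6-methylidene-3,4-dihydro-2H-chromen-5(6H)-one (ortho-quinone methide) | C=C1C(=O)C2=C(OC(C)(C)[C@@H](O)C2)C(C(=O)[C@@H](C)CC)=C1O | intermediate
19 | 6-ethyl-4-hydroxy-5-methyl-3-{[(3S)-3,5,7-trihydroxy-2,2-dimethyl-8-[(2S)-2-methylbutanoyl]chroman-6-yl]methyl}pyran-2-one (CNP0361212.1) | CCc1oc(=O)c(Cc2c(O)c3c(c(C(=O)[C@@H](C)CC)c2O)OC(C)(C)[C@@H](O)C3)c(O)c1C | target

## Step count and risks

Total step count: 10 (steps 2, 8 and 9 prepare the side fragments). Longest linear sequence: 7 steps (1, 3, 4, 5, 6, 7, 10), counted from 1.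

**Step 4 (key step).** The most likely failure is ring opening without productive Claisen closure. The prenyl group makes the ester α-branched and slows the attack of the C6 methylene, so retro-Claisen cleavage of the 1,3-diketone by methoxide, reversible aldol closure, or simple relactonisation on acidification may take over. Slow epimerisation of the chain centre on prolonged heating is a second concern. The fallback keeps the same ring-forming bond but moves the prenylation. It sets out from 1 and 5: the dianion of 1 is acylated with 5 to give 4-hydroxy-6-[(3S)-3-methyl-2-oxopentyl]pyran-2-one F1, the unsubstituted substrate class on which the magnesium methoxide rearrangement is established. F1 is rearranged to (S)-2-methyl-1-(2,4,6-trihydroxyphenyl)butan-1-one F2, and F2 is C-prenylated with prenyl bromide in cold aqueous KOH, which returns to the route at 8. The price is a statistical prenylation with di-C- and O-prenylated by-products to be separated.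

**Step 6.** The main danger is poor facial selectivity at pH 8, where uncatalysed oxidation by KHSO5 and Baeyer–Villiger decomposition of the ketone catalyst compete. Lesser dangers are premature 5-exo closure by the small ionised fraction of the phenol and oxidation of the electron-rich arene. Because the two stereocentres are remote, erosion at C3 would give a diastereomer that is hard to remove. The fallback forms the ring before the oxygen is introduced. It sets out from 9: oxidative cyclisation with DDQ (benzene, 80 °C) gives (S)-1-[5,7-bis(tert-butyldimethylsilyloxy)-2,2-dimethyl-2H-chromen-8-yl]-2-methylbutan-1-one F3. Jacobsen epoxidation with the (S,S)-(salen)MnCl complex and NaOCl (4-phenylpyridine N-oxide, CH2Cl2, 0 °C) should give the (3S,4S)-epoxide F4. Hydrogenolysis of the benzylic C4–O bond (H2, Pd/C, EtOAc) returns to the route at 11.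

**Step 10.** Oligomerisation of the quinone methide, slow loss of dimethylamine, or retro-Mannich scrambling that releases a formaldehyde equivalent and leads to symmetrical methylene-bridged dimers may lower the crossed coupling. The fallback reverses the roles of the two halves. It sets out from 16, which is aminomethylated with Eschenmoser's salt to 3-[(dimethylamino)methyl]-6-ethyl-4-hydroxy-5-methylpyran-2-one F5. Warming F5 with 12 releases 6-ethyl-5-methyl-3-methylidenepyran-2,4-dione F6, which C6 of 12 should capture in a conjugate addition, returning to the route at 19.

**Step 3.** Incomplete dianion formation or slow addition to the α-branched amide would leave free amide base, which can enolise 5 and erode the stereocentre, and would return unchanged 3. The fallback replaces acylation by aldol addition and oxidation. It sets out from 3, whose dianion is added at −78 °C to commercial (S)-2-methylbutanal, a far more reactive electrophile, to give 4-hydroxy-6-[(3S)-2-hydroxy-3-methylpentyl]-3-(3-methylbut-2-enyl)pyran-2-one F7 as a mixture of carbinol epimers. Oxidation with Dess–Martin periodinane (NaHCO3, CH2Cl2) returns to the route at 6. The aldehyde must be used fresh and cold because it epimerises easily.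

**Step 1.** Attack at the tertiary terminus of the allyl complex (reverse prenyl group) or a second allylation at C3 may reduce the yield of 3. The fallback builds the prenyl group in two stages. It sets out from 1, which is C-allylated with allyl acetate under the same palladium catalysis to 3-allyl-4-hydroxy-6-methylpyran-2-one F8. Cross-metathesis with 2-methylbut-2-ene (second-generation Grubbs catalyst, (H2IMes)(PCy3)Cl2Ru=CHPh, CH2Cl2, 40 °C) then returns to the route at 3.

## Further compounds

F1 | step 4 | 4-hydroxy-6-[(3S)-3-methyl-2-oxopentyl]pyran-2-one | O=C(Cc1cc(O)cc(=O)o1)[C@@H](C)CC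
F2 | step 4 | (S)-2-methyl-1-(2,4,6-trihydroxyphenyl)butan-1-one | O=C([C@@H](C)CC)c1c(O)cc(O)cc1O
F3 | step 6 | (S)-1-[5,7-bis(tert-butyldimethylsilyloxy)-2,2-dimethyl-2H-chromen-8-yl]-2-methylbutan-1-one | O=C([C@@H](C)CC)c1c(O[Si](C)(C)C(C)(C)C)cc(O[Si](C)(C)C(C)(C)C)c2c1OC(C)(C)C=C2
F4 | step 6 | (S)-1-[(3S,4S)-5,7-bis(tert-butyldimethylsilyloxy)-3,4-epoxy-2,2-dimethylchroman-8-yl]-2-methylbutan-1-one | O=C([C@@H](C)CC)c1c(O[Si](C)(C)C(C)(C)C)cc(O[Si](C)(C)C(C)(C)C)c2c1OC(C)(C)[C@H]1O[C@H]12
F5 | step 10 | 3-[(dimethylamino)methyl]-6-ethyl-4-hydroxy-5-methylpyran-2-one | CCc1oc(=O)c(CN(C)C)c(O)c1C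
F6 | step 10 | 6-ethyl-5-methyl-3-methylidenepyran-2,4-dione | CCC1=C(C)C(=O)C(=C)C(=O)O1
F7 | step 3 | 4-hydroxy-6-[(3S)-2-hydroxy-3-methylpentyl]-3-(3-methylbut-2-enyl)pyran-2-one | OC(Cc1cc(O)c(CC=C(C)C)c(=O)o1)[C@@H](C)CC
F8 | step 1 | 3-allyl-4-hydroxy-6-methylpyran-2-one | Cc1cc(O)c(CC=C)c(=O)o1
A1 | alternative 1 | tri-O-benzyl ether of the target | CCc1oc(=O)c(Cc2c(OCc4ccccc4)c3c(c(C(=O)[C@@H](C)CC)c2OCc2ccccc2)OC(C)(C)[C@@H](OCc2ccccc2)C3)c(O)c1C
A2 | alternative 1 | 2-{[(3S)-3,5,7-tris(benzyloxy)-2,2-dimethyl-8-[(2S)-2-methylbutanoyl]chroman-6-yl]methyl}malonyl dichloride | O=C(Cl)C(Cc1c(OCc2ccccc2)c2c(c(C(=O)[C@@H](C)CC)c1OCc1ccccc1)OC(C)(C)[C@@H](OCc1ccccc1)C2)C(=O)Cl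
A3 | alternative 2 | 5-tert-butoxy-2-[(1S,2S)-1-(tert-butyldimethylsilyloxy)-2-methylbutyl]-6-(3-methylbut-2-enyl)-3-(triisopropylsilyloxy)phenol | CC[C@H](C)[C@@H](c1c(O)c(CC=C(C)C)c(OC(C)(C)C)cc1O[Si](C(C)C)(C(C)C)C(C)C)O[Si](C)(C)C(C)(C)C
A4 | alternative 2 | 3-tert-butoxy-4-(3-methylbut-2-enyl)cyclobut-2-en-1-one | O=C1C=C(OC(C)(C)C)C1CC=C(C)C
A5 | alternative 2 | (3S,4S)-3-(tert-butyldimethylsilyloxy)-4-methyl-1-(triisopropylsilyloxy)hex-1-yne | CC[C@H](C)[C@@H](C#CO[Si](C(C)C)(C(C)C)C(C)C)O[Si](C)(C)C(C)(C)C
A6 | alternative 3 | (S)-1-[(3S,4S)-5,7-bis(benzyloxy)-3,4-epoxy-2,2-dimethylchroman-8-yl]-2-methylbutan-1-one | O=C([C@@H](C)CC)c1c(OCc2ccccc2)cc(OCc2ccccc2)c2c1OC(C)(C)[C@H]1O[C@H]12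
A7 | alternative 3 | (S)-1-[5,7-bis(benzyloxy)-2,2-dimethyl-2H-chromen-8-yl]-2-methylbutan-1-one | O=C([C@@H](C)CC)c1c(OCc2ccccc2)cc(OCc2ccccc2)c2c1OC(C)(C)C=C2
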